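**Retrosynthetic overview**

- Target 21 comes from bis-phenol 18 by Friedel–Crafts butyrylation at C1 of each ring A, then BCl3 removal of the C6 ethyl ethers and the three benzyl ethers.
- The strategy rests on ring A (C1 butyryl, C2 OH, C3 Me, C4 OMe, C5 bridge, C6 OH): C3 and C4 are the two alkyne carbons of 1-methoxypropyne 13, and C5, C6, C1 and C2 are the four ring carbons of a 2-substituted 3-ethoxycyclobutenone, so a twofold benzannulation of bis-cyclobutenone 10 makes the C2–C3 and C4–C5 bonds of both rings A.
- Bis-cyclobutenone 10 comes from ketene [2+2] addition to bis(ynol ether) 9, which comes from Negishi coupling of bis(benzylic bromide) 5 with ethoxyethynylzinc chloride.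
- Dibromide 5 comes from 2,4,6-trihydroxyacetophenone 1 by diformylation, benzylation, reduction and bromination; the central ring is bought and both rings A are formed last, in the same operation.

Key step: step 8

Remark: the target has no stereocentre, so no stereocontrol is needed; ketene for step 6 is taken from pyrolysis of acetone, and 1-methoxypropyne is made in step 7 because its commercial supply is not assumed.

**Step 1**
Reactants: 1 2,4,6-trihydroxyacetophenone
Product: 2 5-acetyl-2,4,6-trihydroxybenzene-1,3-dicarbaldehyde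
Conditions: Cl2CHOMe (5 equiv), TiCl4 (6 equiv), CH2Cl2, 0 °C→rt; then 1 M HCl, 0 °C
Reagents that add atoms: dichloromethyl methyl ether COC(Cl)Cl; water O
Why: Rieche formylation of the titanium phenoxide, in which each of the two open ring positions is ortho or para to all three oxygens so that both should be formylated, the aldehydes being released on hydrolysis of the α-chloro ethers.

**Step 2**
Reactants: 2 5-acetyl-2,4,6-trihydroxybenzene-1,3-dicarbaldehyde
Product: 3 5-acetyl-2,4,6-tris(benzyloxy)benzene-1,3-dicarbaldehyde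
Conditions: BnBr (4.5 equiv), K2CO3, DMF, 60 °C
Reagents that add atoms: benzyl bromide BrCc1ccccc1
Why: Williamson ether synthesis, in which K2CO3 in DMF should direct benzylation to oxygen because every ring carbon is substituted and C-benzylation would cost the aromaticity.

**Step 3**
Reactants: 3 5-acetyl-2,4,6-tris(benzyloxy)benzene-1,3-dicarbaldehyde
Product: 4 1-[2,4,6-tris(benzyloxy)-3,5-bis(hydroxymethyl)phenyl]ethan-1-one
Conditions: NaBH4 (1.1 equiv), THF/MeOH, −20 °C
Reagents that add atoms: none
Why: Chemoselective borohydride reduction, the two aldehydes being far more electrophilic than the methyl ketone, which is twisted out of conjugation and shielded by two ortho benzyloxy groups.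

**Step 4**
Reactants: 4 1-[2,4,6-tris(benzyloxy)-3,5-bis(hydroxymethyl)phenyl]ethan-1-one
Product: 5 1-[2,4,6-tris(benzyloxy)-3,5-bis(bromomethyl)phenyl]ethan-1-one
Conditions: PBr3 (0.8 equiv), CH2Cl2, 0 °C; crude product used at once
Reagents that add atoms: phosphorus tribromide BrP(Br)Br
Why: Bromination of benzylic alcohols through their phosphite esters, which should be fast at the electron-rich benzylic carbons, the labile dibromide being carried on without chromatography.

**Step 5**
Reactants: 5 1-[2,4,6-tris(benzyloxy)-3,5-bis(bromomethyl)phenyl]ethan-1-one; 6 ethoxyacetylene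
Product: 9 1-[2,4,6-tris(benzyloxy)-3,5-bis(3-ethoxyprop-2-yn-1-yl)phenyl]ethan-1-one, via lithium ethoxyacetylide 7 (not isolated), via ethoxyethynylzinc chloride 8 (not isolated)
Conditions: 6 (2.6 equiv), n-BuLi, THF, −78 °C; ZnCl2, −78→0 °C; then 5, Pd(PPh3)4 (5 mol%), THF, 0 °C→rt; filtration through basic Al2O3
Reagents that add atoms: none
Why: Negishi coupling of an alkynylzinc with a benzylic bromide, in which zerovalent palladium should insert readily into the benzylic C–Br bonds and the zinc acetylide, unlike the lithium or magnesium acetylide, should leave the acetyl group untouched.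

**Step 6**
Reactants: 9 1-[2,4,6-tris(benzyloxy)-3,5-bis(3-ethoxyprop-2-yn-1-yl)phenyl]ethan-1-one
Product: 10 1-{2,4,6-tris(benzyloxy)-3,5-bis[(2-ethoxy-4-oxocyclobut-1-en-1-yl)methyl]phenyl}ethan-1-one
Conditions: ketene (excess, from pyrolysis of acetone), CH2Cl2, 0 °C→rt
Reagents that add atoms: ketene C=C=O
Why: [2+2] cycloaddition of ketene with a 1-alkoxyalkyne, in which the nucleophilic carbon-substituted alkyne carbon bonds to the ketene carbonyl carbon so that each arm should give only the 2-substituted 3-ethoxycyclobutenone.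

**Step 7**
Reactants: 11 chloroacetaldehyde dimethyl acetal
Product: 13 1-methoxyprop-1-yne, via sodium methoxyacetylide 12 (not isolated)
Conditions: NaNH2 (3 equiv), liquid NH3, −33 °C; then MeI, −33 °C→rt; distillation
Reagents that add atoms: iodomethane CI
Why: Twofold base-induced elimination (methanol, then HCl) should give the sodium alkoxyacetylide, which is C-methylated in the same flask by acetylide alkylation in liquid ammonia.

**Step 8**
Reactants: 10 1-{2,4,6-tris(benzyloxy)-3,5-bis[(2-ethoxy-4-oxocyclobut-1-en-1-yl)methyl]phenyl}ethan-1-one; 13 1-methoxyprop-1-yne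
Product: 18 1-{2,4,6-tris(benzyloxy)-3,5-bis[(6-ethoxy-4-hydroxy-2-methoxy-3-methylphenyl)methyl]phenyl}ethan-1-one, via bis(vinylketene) 14 (not isolated), via bis(4-vinylcyclobutenone) 15 (not isolated), via bis(dienylketene) 16 (not isolated), via bis(cyclohexa-2,4-dienone) 17 (not isolated)
Conditions: 13 (8 equiv), toluene, sealed tube, 80→140 °C
Reagents that add atoms: none
Why: Proposed new method: each 3-ethoxycyclobutenone should open thermally (four-electron electrocyclic) to a (1-ethoxyvinyl)ketene, whose central carbon is attacked by the nucleophilic methyl-bearing carbon of 13 in a regioselective [2+2] cycloaddition, and the resulting 4-vinylcyclobutenone reopens to a dienylketene. The closest known reaction type is the Danheiser benzannulation of 3-alkyl- and 3-aryl-cyclobutenones with alkoxy- and siloxyalkynes; a 3-alkoxycyclobutenone partner and a twofold version have not been shown, and the vinylogous-ester stabilisation of the four-membered ring is expected to raise the temperature of the first opening, hence the ramp to 140 °C. Each ring A closes by thermal six-electron disrotatory electrocyclisation of the dienylketene, joining the ketene carbon (C2) to the CH2 terminus of the ethoxyvinyl group (C1), and tautomerisation of the cyclohexa-2,4-dienone gives the phenol, the net new bonds per ring being C2–C3 and C4–C5. No stereocentre is left in 18, and the quaternary centres of 15 and the alkene geometry of 16 do not matter because the ring openings are reversible and only the isomer with ketene and ethoxyvinyl groups cis can cyclise. The step needs [2+2] regioselectivity, which the polarisation of the ynol ether secures (OMe ends next to the bridge carbon, OH next to methyl), and it needs each ketene to be taken by the alkyne and not by phenol already formed, which the excess of 13 secures; the O-methyl group of 13 has no β-hydrogen, so the alkyne cannot fragment by retro-ene loss of an alkene at this temperature.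

**Step 9**
Reactants: 18 1-{2,4,6-tris(benzyloxy)-3,5-bis[(6-ethoxy-4-hydroxy-2-methoxy-3-methylphenyl)methyl]phenyl}ethan-1-one; 19 butyryl chloride
Product: 20 1-{2,4,6-tris(benzyloxy)-3,5-bis[(5-butanoyl-6-ethoxy-4-hydroxy-2-methoxy-3-methylphenyl)methyl]phenyl}ethan-1-one
Conditions: TiCl4 (4 equiv), 19 (3 equiv), CH2Cl2, −40→0 °C
Reagents that add atoms: none
Why: Friedel–Crafts acylation directed by the titanium phenoxide (ortho-acylation of a phenol), C1 of each ring A being the only unsubstituted carbon of the electron-rich rings and lying ortho to OH, ortho to OEt and para to OMe.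

**Step 10**
Reactants: 20 1-{2,4,6-tris(benzyloxy)-3,5-bis[(5-butanoyl-6-ethoxy-4-hydroxy-2-methoxy-3-methylphenyl)methyl]phenyl}ethan-1-one
Product: 21 1-{2,4,6-trihydroxy-3,5-bis[(3-butanoyl-2,4-dihydroxy-6-methoxy-5-methylphenyl)methyl]phenyl}ethan-1-one (CNP0184345.0)
Conditions: BCl3 (12 equiv), C6HMe5, CH2Cl2, −78→0 °C; then MeOH, H2O
Reagents that add atoms: none
Why: Lewis-acid ether cleavage with BCl3, in which the benzyl ethers should fall at low temperature with pentamethylbenzene as cation trap and the C6 ethyl ethers through the six-membered boron chelate with the neighbouring butyryl carbonyl, while the C4 methyl ethers, which have no carbonyl neighbour, should stay.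

**Compound list**

1 | 2,4,6-trihydroxyacetophenone | CC(=O)c1c(O)cc(O)cc1O | starting material
2 | 5-acetyl-2,4,6-trihydroxybenzene-1,3-dicarbaldehyde | CC(=O)c1c(O)c(C=O)c(O)c(C=O)c1O | intermediate
3 | 5-acetyl-2,4,6-tris(benzyloxy)benzene-1,3-dicarbaldehyde | CC(=O)c1c(OCc2ccccc2)c(C=O)c(OCc2ccccc2)c(C=O)c1OCc1ccccc1 | intermediate
4 | 1-[2,4,6-tris(benzyloxy)-3,5-bis(hydroxymethyl)phenyl]ethan-1-one | CC(=O)c1c(OCc2ccccc2)c(CO)c(OCc2ccccc2)c(CO)c1OCc1ccccc1 | intermediate
5 | 1-[2,4,6-tris(benzyloxy)-3,5-bis(bromomethyl)phenyl]ethan-1-one | CC(=O)c1c(OCc2ccccc2)c(CBr)c(OCc2ccccc2)c(CBr)c1OCc1ccccc1 | intermediate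
6 | ethoxyacetylene | C#COCC | starting material
7 | lithium ethoxyacetylide (formed in the flask, not isolated) | [Li]C#COCC | intermediate
8 | ethoxyethynylzinc chloride (formed in the flask, not isolated) | Cl[Zn]C#COCC | intermediate
9 | 1-[2,4,6-tris(benzyloxy)-3,5-bis(3-ethoxyprop-2-yn-1-yl)phenyl]ethan-1-one, the bis(ynol ether) | CC(=O)c1c(OCc2ccccc2)c(CC#COCC)c(OCc2ccccc2)c(CC#COCC)c1OCc1ccccc1 | intermediate
10 | 1-{2,4,6-tris(benzyloxy)-3,5-bis[(2-ethoxy-4-oxocyclobut-1-en-1-yl)methyl]phenyl}ethan-1-one, the bis-cyclobutenone | CC(=O)c1c(OCc2ccccc2)c(CC2=C(OCC)CC2=O)c(OCc2ccccc2)c(CC2=C(OCC)CC2=O)c1OCc1ccccc1 | intermediate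
11 | chloroacetaldehyde dimethyl acetal (2-chloro-1,1-dimethoxyethane) | COC(CCl)OC | starting material
12 | sodium methoxyacetylide (formed in the flask, not isolated) | [Na]C#COC | intermediate
13 | 1-methoxyprop-1-yne | CC#COC | intermediate
14 | bis(vinylketene): each arm ArCH2–C(=C=O)–C(OEt)=CH2 (not isolated; both arms drawn at the same stage) | CC(=O)c1c(OCc2ccccc2)c(CC(=C=O)C(=C)OCC)c(OCc2ccccc2)c(CC(=C=O)C(=C)OCC)c1OCc1ccccc1 | intermediate
15 | bis(4-vinylcyclobutenone): each arm a 4-(arylmethyl)-4-(1-ethoxyvinyl)-3-methoxy-2-methylcyclobut-2-en-1-one (not isolated; mixture of diastereomers at the two transient quaternary carbons) | CC(=O)c1c(OCc2ccccc2)c(CC2(C(=C)OCC)C(=O)C(C)=C2OC)c(OCc2ccccc2)c(CC2(C(=C)OCC)C(=O)C(C)=C2OC)c1OCc1ccccc1 | intermediate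
16 | bis(dienylketene): each arm O=C=C(Me)–C(OMe)=C(CH2Ar)–C(OEt)=CH2, drawn as the reacting isomer with ketenyl and ethoxyvinyl groups cis on the central alkene (not isolated) | CC(=O)c1c(OCc2ccccc2)c(C/C(C(=C)OCC)=C(\OC)C(C)=C=O)c(OCc2ccccc2)c(C/C(C(=C)OCC)=C(\OC)C(C)=C=O)c1OCc1ccccc1 | intermediate
17 | bis(cyclohexa-2,4-dienone): each arm a 4-(arylmethyl)-5-ethoxy-3-methoxy-2-methylcyclohexa-2,4-dien-1-one (not isolated) | CC(=O)c1c(OCc2ccccc2)c(CC2=C(OCC)CC(=O)C(C)=C2OC)c(OCc2ccccc2)c(CC2=C(OCC)CC(=O)C(C)=C2OC)c1OCc1ccccc1 | intermediate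
18 | 1-{2,4,6-tris(benzyloxy)-3,5-bis[(6-ethoxy-4-hydroxy-2-methoxy-3-methylphenyl)methyl]phenyl}ethan-1-one | CC(=O)c1c(OCc2ccccc2)c(Cc2c(OC)c(C)c(O)cc2OCC)c(OCc2ccccc2)c(Cc2c(OC)c(C)c(O)cc2OCC)c1OCc1ccccc1 | intermediate
19 | butyryl chloride | CCCC(Cl)=O | starting material
20 | 1-{2,4,6-tris(benzyloxy)-3,5-bis[(5-butanoyl-6-ethoxy-4-hydroxy-2-methoxy-3-methylphenyl)methyl]phenyl}ethan-1-one | CC(=O)c1c(OCc2ccccc2)c(Cc2c(OC)c(C)c(O)c(C(=O)CCC)c2OCC)c(OCc2ccccc2)c(Cc2c(OC)c(C)c(O)c(C(=O)CCC)c2OCC)c1OCc1ccccc1 | intermediate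
21 | 1-{2,4,6-trihydroxy-3,5-bis[(3-butanoyl-2,4-dihydroxy-6-methoxy-5-methylphenyl)methyl]phenyl}ethan-1-one (CNP0184345.0) | CCCC(=O)c1c(O)c(C)c(OC)c(Cc2c(O)c(Cc3c(O)c(C)c(OC)c(C(=O)CCC)c3O)c(O)c(C(C)=O)c2O)c1O | target

**Step count and risks**

Total step count: 10. Longest linear sequence: 9 steps (steps 1–6 and 8–10; step 7 is a one-step side branch).

Steps most likely to fail:

Step 8. The vinylogous-ester cyclobutenone may not open before the ynol ether and the ketene intermediates oligomerise. The phenol formed on the first arm may also capture the ketene of the second arm, so that only one arm is annulated. The fallback uses known chemistry and sets out from diol 4. Friedel–Crafts benzylation with 4 (catalytic Sc(OTf)3, CH2Cl2/MeNO2, 0 °C) of aspidinol F1, a purchasable natural product, at its only free ring carbon should give the tri-O-benzyl ether of the target F2. Hydrogenolysis (H2, Pd/C, EtOAc) then returns to the route at target 21.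

Step 5. The doubly activated bis(benzylic bromide) may ionise or homocouple faster than it cross-couples, and the ynol ether arms may hydrate during isolation. The fallback reverses the polarity and sets out from dibromide 5. Zinc insertion (Zn dust, LiCl, THF, 0 °C) should give the bis(benzylzinc bromide) F3. Negishi coupling (Pd(PPh3)4, THF, rt) with 2-bromo-3-ethoxycyclobut-2-en-1-one F4, made from commercial 3-ethoxycyclobut-2-en-1-one and N-bromosuccinimide, then returns to the route at bis-cyclobutenone 10 and bypasses 9 and the ketene step.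

Step 9. TiCl4 may strip benzyl ethers, leading to re-benzylation or O-acylation of the freed phenols, and the acid may cleave the electron-rich diarylmethane bridges. The fallback avoids strong Lewis acid and sets out from 18. Magnesium-mediated ortho-formylation (MgCl2, Et3N, paraformaldehyde, MeCN, reflux) should give the bis(salicylaldehyde) F5. n-PrMgBr (excess, THF, −78 °C) should add to the aldehydes in preference to the hindered acetyl group to give the bis(carbinol) F6. Oxidation with MnO2 (CH2Cl2, rt) returns to the route at 20.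

**Further compounds**

F1 | step 8 | aspidinol, 1-(2,6-dihydroxy-4-methoxy-3-methylphenyl)butan-1-one (purchased) | CCCC(=O)c1c(O)cc(OC)c(C)c1O
F2 | step 8 | tri-O-benzyl ether of the target, 1-{2,4,6-tris(benzyloxy)-3,5-bis[(3-butanoyl-2,4-dihydroxy-6-methoxy-5-methylphenyl)methyl]phenyl}ethan-1-one | CCCC(=O)c1c(O)c(C)c(OC)c(Cc2c(OCc3ccccc3)c(Cc3c(O)c(C)c(OC)c(C(=O)CCC)c3O)c(OCc3ccccc3)c(C(C)=O)c2OCc2ccccc2)c1O
F3 | step 5 | bis(benzylzinc bromide) from 5 | CC(=O)c1c(OCc2ccccc2)c(C[Zn]Br)c(OCc2ccccc2)c(C[Zn]Br)c1OCc1ccccc1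
F4 | step 5 | 2-bromo-3-ethoxycyclobut-2-en-1-one | CCOC1=C(Br)C(=O)C1
F5 | step 9 | bis(salicylaldehyde), 1-{2,4,6-tris(benzyloxy)-3,5-bis[(6-ethoxy-5-formyl-4-hydroxy-2-methoxy-3-methylphenyl)methyl]phenyl}ethan-1-one | CC(=O)c1c(OCc2ccccc2)c(Cc2c(OC)c(C)c(O)c(C=O)c2OCC)c(OCc2ccccc2)c(Cc2c(OC)c(C)c(O)c(C=O)c2OCC)c1OCc1ccccc1
F6 | step 9 | bis(carbinol), 1-{2,4,6-tris(benzyloxy)-3,5-bis[(6-ethoxy-4-hydroxy-5-(1-hydroxybutyl)-2-methoxy-3-methylphenyl)methyl]phenyl}ethan-1-one, mixture of diastereomers | CC(=O)c1c(OCc2ccccc2)c(Cc2c(OC)c(C)c(O)c(C(O)CCC)c2OCC)c(OCc2ccccc2)c(Cc2c(OC)c(C)c(O)c(C(O)CCC)c2OCC)c1OCc1ccccc1
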